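**Retrosynthetic overview**
- Target ⇐ fluoride removal of two aryl silyl ethers from a protected lactone.
- Key step: one radical cascade makes the lactone C2–C3 bond (5-exo closure of an alkoxycarbonyl radical onto a vinyl group) and the ArCH2–C bond (nickel capture of the resulting primary radical with an aryl bromide). This closes the only ring formed in the route, the γ-lactone, and sets C3 trans to C4.
- The homoallylic oxalate ⇐ anti-1,3-diol from an iridium-catalysed (hydroxymethyl)allylation of a silyl-protected vanillin with vinyl ethylene carbonate, which sets the carbinol carbon and C4.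
- Both aryl units ⇐ one silyl-protected 4-bromoguaiacol ⇐ guaiacol ⇐ catechol + MeI; the arene rings are carried through unchanged.

Abbreviation: Ar = 3-methoxy-4-[tri(propan-2-yl)silyloxy]phenyl.
Assumption: (S)-SEGPHOS is taken to give the 1S carbinol in step 5, by analogy with related iridium-catalysed allylations of aryl aldehydes; if the sense is opposite, the (R)-ligand is used with no other change.

**Step 1**
Reactants: 1 catechol (benzene-1,2-diol)
Product: 2 guaiacol (2-methoxyphenol)
Conditions: MeI (1.0 equiv), K2CO3 (1.0 equiv), acetone, reflux, N2 (1 in two-fold excess; acid–base extraction)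
Reagents that add atoms: iodomethane (CI)
Why: Williamson mono-O-methylation, in which only the mono-phenoxide of catechol forms with one equivalent of carbonate, excess diol with limiting MeI suppresses dimethylation, and extraction separates 2 from catechol and veratrole.

**Step 2**
Reactants: 2 guaiacol
Product: 3 4-bromo-2-methoxyphenol
Conditions: NBS (1.0 equiv), MeCN, 0 °C
Reagents that add atoms: N-bromosuccinimide (O=C1CCC(=O)N1Br)
Why: Electrophilic aromatic bromination, directed by the free hydroxyl (the stronger donor) to its unhindered para position.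

**Step 3**
Reactants: 3 4-bromo-2-methoxyphenol
Product: 4 (4-bromo-2-methoxyphenoxy)tri(propan-2-yl)silane (Ar–Br)
Conditions: TIPSCl, imidazole, DMF, rt
Reagents that add atoms: chlorotri(propan-2-yl)silane (CC(C)[Si](Cl)(C(C)C)C(C)C)
Why: Imidazole-promoted phenol silylation; the bulky silyl ether survives BuLi, mild base and photoredox conditions and is removed by fluoride at the end.

**Step 4**
Reactants: 4 (4-bromo-2-methoxyphenoxy)tri(propan-2-yl)silane
Product: 7 3-methoxy-4-[tri(propan-2-yl)silyloxy]benzaldehyde (Ar–CHO), via aryllithium 5 (not isolated), via lithium aminoalkoxide 6 (not isolated)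
Conditions: n-BuLi, THF, −78 °C; DMF, −78 → 0 °C; aq. NH4Cl
Reagents that add atoms: N,N-dimethylformamide (CN(C)C=O)
Why: Bromine–lithium exchange outruns any deprotonation at −78 °C and aryllithium 5 is formylated by DMF (Bouveault aldehyde synthesis), adduct 6 collapsing to the aldehyde only on work-up so that no over-addition occurs.

**Step 5**
Reactants: 7 3-methoxy-4-[tri(propan-2-yl)silyloxy]benzaldehyde; 8 vinyl ethylene carbonate (4-ethenyl-1,3-dioxolan-2-one, racemic)
Product: 9 (1S,2R)-2-ethenyl-1-Ar-propane-1,3-diol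
Conditions: [Ir(cod)Cl]2 (2.5 mol %), (S)-SEGPHOS (5 mol %), 4-cyano-3-nitrobenzoic acid (10 mol %), K3PO4 (10 mol %), i-PrOH (2 equiv), THF, 60 °C
Reagents that add atoms: none
Why: Iridium-catalysed transfer-hydrogenative carbonyl (hydroxymethyl)allylation (Krische type), in which the catalyst ionises the allylic carbonate with loss of CO2, isopropanol supplies the hydrogen, and the (E)-σ-allyl iridium adds through a closed chair transition state that gives the anti 1,3-diol (2R) while the chiral bisphosphine selects the aldehyde face that gives the 1S carbinol.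

**Step 6**
Reactants: 9 (1S,2R)-2-ethenyl-1-Ar-propane-1,3-diol
Product: 11 cesium (2R)-2-[(S)-hydroxy(Ar)methyl]but-3-en-1-yl oxalate, via chlorooxoacetate ester 10 (not isolated)
Conditions: (COCl)2 (1.5 equiv, inverse addition of 9), 2,6-lutidine, CH2Cl2, −78 °C; aq. CsHCO3, −78 → 0 °C
Reagents that add atoms: oxalyl chloride (O=C(Cl)C(Cl)=O); water (O); cesium hydrogen carbonate ([Cs+].OC([O-])=O)
Why: Kinetically selective O-acylation of the unhindered primary hydroxyl over the branched benzylic secondary one at low temperature, then hydrolysis of the acid chloride under bicarbonate buffering, which gives the oxalate half-ester directly as its cesium salt without exposing the acid-labile benzylic alcohol to HCl.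

**Step 7 (key step)**
Reactants: 11 cesium (2R)-2-[(S)-hydroxy(Ar)methyl]but-3-en-1-yl oxalate; 4 (4-bromo-2-methoxyphenoxy)tri(propan-2-yl)silane (1.5 equiv)
Product: 14 (3R,4R)-3-(Ar-methyl)-4-[(S)-hydroxy(Ar)methyl]oxolan-2-one, via alkoxycarbonyl radical 12 (not isolated), via lactonylmethyl radical 13 (not isolated)
Conditions: Ir[dF(CF3)ppy]2(dtbbpy)PF6 (2 mol %), NiBr2(dtbbpy) (10 mol %), DMSO/1,4-dioxane, blue LEDs, 25 °C, degassed
Reagents that add atoms: none
Why: Metallaphotoredox alkoxycarbonyl-radical cyclisation/cross-coupling cascade, in which the excited photocatalyst oxidises the oxalate, loss of one CO2 gives radical 12, this closes 5-exo-trig onto the vinyl group through a chair-like Beckwith–Houk transition state with the large CH(OH)Ar group pseudo-equatorial so that the new exocyclic CH2 is trans to it (3R), and primary radical 13 is captured by the aryl–nickel species formed from 4 and reductively eliminated as the benzylic C–C bond.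

**Step 8**
Reactants: 14 (3R,4R)-3-(Ar-methyl)-4-[(S)-hydroxy(Ar)methyl]oxolan-2-one
Product: 15 (3R,4R)-4-[(S)-hydroxy(4-hydroxy-3-methoxyphenyl)methyl]-3-[(4-hydroxy-3-methoxyphenyl)methyl]oxolan-2-one (target)
Conditions: TBAF (2.4 equiv), AcOH (2.4 equiv), THF, 0 °C
Reagents that add atoms: none
Why: Fluoride cleavage of the two aryl silyl ethers, buffered with acetic acid so that no phenoxide persists and neither quinone-methide epimerisation at the carbinol carbon nor base-induced epimerisation or translactonisation of the lactone can occur.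

**Compound list**
1 | catechol (benzene-1,2-diol) | Oc1ccccc1O | starting material
2 | guaiacol (2-methoxyphenol) | COc1ccccc1O | intermediate
3 | 4-bromo-2-methoxyphenol | COc1cc(Br)ccc1O | intermediate
4 | (4-bromo-2-methoxyphenoxy)tri(propan-2-yl)silane | COc1cc(Br)ccc1O[Si](C(C)C)(C(C)C)C(C)C | intermediate
5 | {3-methoxy-4-[tri(propan-2-yl)silyloxy]phenyl}lithium | COc1cc([Li])ccc1O[Si](C(C)C)(C(C)C)C(C)C | intermediate
6 | lithium (dimethylamino){3-methoxy-4-[tri(propan-2-yl)silyloxy]phenyl}methanolate (aminal carbon racemic) | COc1cc(C(O[Li])N(C)C)ccc1O[Si](C(C)C)(C(C)C)C(C)C | intermediate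
7 | 3-methoxy-4-[tri(propan-2-yl)silyloxy]benzaldehyde | COc1cc(C=O)ccc1O[Si](C(C)C)(C(C)C)C(C)C | intermediate
8 | vinyl ethylene carbonate (4-ethenyl-1,3-dioxolan-2-one, racemic) | C=CC1COC(=O)O1 | starting material
9 | (1S,2R)-2-ethenyl-1-{3-methoxy-4-[tri(propan-2-yl)silyloxy]phenyl}propane-1,3-diol | OC[C@@H](C=C)[C@H](O)c1ccc(O[Si](C(C)C)(C(C)C)C(C)C)c(OC)c1 | intermediate
10 | (2R)-2-[(S)-hydroxy{3-methoxy-4-[tri(propan-2-yl)silyloxy]phenyl}methyl]but-3-en-1-yl chloro(oxo)acetate | O=C(Cl)C(=O)OC[C@@H](C=C)[C@H](O)c1ccc(O[Si](C(C)C)(C(C)C)C(C)C)c(OC)c1 | intermediate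
11 | cesium (2R)-2-[(S)-hydroxy{3-methoxy-4-[tri(propan-2-yl)silyloxy]phenyl}methyl]but-3-en-1-yl oxalate | [Cs+].[O-]C(=O)C(=O)OC[C@@H](C=C)[C@H](O)c1ccc(O[Si](C(C)C)(C(C)C)C(C)C)c(OC)c1 | intermediate
12 | {(2R)-2-[(S)-hydroxy{3-methoxy-4-[tri(propan-2-yl)silyloxy]phenyl}methyl]but-3-en-1-yl}oxycarbonyl radical | O=[C]OC[C@@H](C=C)[C@H](O)c1ccc(O[Si](C(C)C)(C(C)C)C(C)C)c(OC)c1 | intermediate
13 | {(3R,4R)-4-[(S)-hydroxy{3-methoxy-4-[tri(propan-2-yl)silyloxy]phenyl}methyl]-2-oxooxolan-3-yl}methyl radical | [CH2][C@H]1C(=O)OC[C@@H]1[C@H](O)c1ccc(O[Si](C(C)C)(C(C)C)C(C)C)c(OC)c1 | intermediate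
14 | (3R,4R)-4-[(S)-hydroxy{3-methoxy-4-[tri(propan-2-yl)silyloxy]phenyl}methyl]-3-({3-methoxy-4-[tri(propan-2-yl)silyloxy]phenyl}methyl)oxolan-2-one | COc1cc(C[C@H]2C(=O)OC[C@@H]2[C@H](O)c2ccc(O[Si](C(C)C)(C(C)C)C(C)C)c(OC)c2)ccc1O[Si](C(C)C)(C(C)C)C(C)C | intermediate
15 | (3R,4R)-4-[(S)-hydroxy(4-hydroxy-3-methoxyphenyl)methyl]-3-[(4-hydroxy-3-methoxyphenyl)methyl]oxolan-2-one | COc1cc(C[C@H]2C(=O)OC[C@@H]2[C@H](O)c2ccc(O)c(OC)c2)ccc1O | target

Total step count: 8.
Longest linear sequence: 8 steps (1 → 2 → 3 → 4 → 7 → 9 → 11 → 14 → 15; bromide 4 re-enters at step 7).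

**Steps most likely to fail, with fallbacks**

Step 7. The risks are capture of radical 12 by nickel before it cyclises (giving an aryl ester), 1,5-hydrogen transfer from the benzylic carbinol C–H, and only moderate trans selectivity. The fallback separates the two bond formations and sets out from diol 9. A Heck arylation with bromide 4 (Pd(OAc)2, P(o-tol)3, Et3N, MeCN, 80 °C) gives (1S,2R)-1-Ar-2-[(E)-2-Ar-ethenyl]propane-1,3-diol F1. Selective oxalylation under the step 6 conditions gives its cesium oxalate F2. Irradiation of F2 with Ir[dF(CF3)ppy]2(dtbbpy)PF6 and a catalytic arenethiol in wet DME, without nickel, closes the lactone by 5-exo attack of the alkoxycarbonyl radical on the styrene through the same chair-like transition state, and the benzylic radical is quenched by hydrogen-atom transfer from the thiol. This comes back to the route at 14.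

Step 6. The risk is that oxalyl chloride does not discriminate between the two hydroxyls and gives the bis-oxalate or the seven-membered cyclic oxalate. The fallback differentiates the hydroxyls by silyl chemistry and sets out from 9. TESOTf with 2,6-lutidine in CH2Cl2 gives bis(triethylsilyl) ether F3. HF·pyridine buffered with pyridine in THF at 0 °C removes only the primary silyl group to give (2R)-2-[(S)-Ar(triethylsilyloxy)methyl]but-3-en-1-ol F4. Excess oxalyl chloride followed by aqueous CsHCO3 then gives cesium oxalate F5. The step 7 conditions with bromide 4 give the silyl-protected lactone F6. The step 8 conditions remove all three silyl groups, and the fallback comes back to the route at 15.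

Step 5. The risks are slow coupling of this electron-rich aldehyde, incomplete anti selectivity and the unverified sense of induction. The fallback reaches the diol by a chromium-mediated vinylogous Reformatsky addition and sets out from 7. Commercial methyl (E)-4-bromobut-2-enoate, CrCl2 (10 mol %) with a chiral carbazole bis(oxazoline) ligand, Mn, TMSCl and Et3N in THF, followed by mild desilylation, give methyl (2S,3S)-2-ethenyl-3-hydroxy-3-Ar-propanoate F7. The carbon–carbon bond forms at the ester α-carbon through a closed transition state, which gives the anti isomer. LiBH4 in THF at 0 °C reduces the ester to the primary alcohol, and the fallback comes back to the route at 9.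

**Further compounds**
F1 | step 7 | (1S,2R)-1-{3-methoxy-4-[tri(propan-2-yl)silyloxy]phenyl}-2-[(E)-2-{3-methoxy-4-[tri(propan-2-yl)silyloxy]phenyl}ethenyl]propane-1,3-diol | OC[C@@H](/C=C/c1ccc(O[Si](C(C)C)(C(C)C)C(C)C)c(OC)c1)[C@H](O)c1ccc(O[Si](C(C)C)(C(C)C)C(C)C)c(OC)c1
F2 | step 7 | cesium (2R,3E)-2-[(S)-hydroxy{3-methoxy-4-[tri(propan-2-yl)silyloxy]phenyl}methyl]-4-{3-methoxy-4-[tri(propan-2-yl)silyloxy]phenyl}but-3-en-1-yl oxalate | [Cs+].[O-]C(=O)C(=O)OC[C@@H](/C=C/c1ccc(O[Si](C(C)C)(C(C)C)C(C)C)c(OC)c1)[C@H](O)c1ccc(O[Si](C(C)C)(C(C)C)C(C)C)c(OC)c1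
F3 | step 6 | (1S,2R)-2-ethenyl-1-{3-methoxy-4-[tri(propan-2-yl)silyloxy]phenyl}propane-1,3-diol bis(triethylsilyl) ether | CC[Si](CC)(CC)OC[C@@H](C=C)[C@H](O[Si](CC)(CC)CC)c1ccc(O[Si](C(C)C)(C(C)C)C(C)C)c(OC)c1
F4 | step 6 | (2R)-2-[(S)-{3-methoxy-4-[tri(propan-2-yl)silyloxy]phenyl}(triethylsilyloxy)methyl]but-3-en-1-ol | OC[C@@H](C=C)[C@H](O[Si](CC)(CC)CC)c1ccc(O[Si](C(C)C)(C(C)C)C(C)C)c(OC)c1
F5 | step 6 | cesium (2R)-2-[(S)-{3-methoxy-4-[tri(propan-2-yl)silyloxy]phenyl}(triethylsilyloxy)methyl]but-3-en-1-yl oxalate | [Cs+].[O-]C(=O)C(=O)OC[C@@H](C=C)[C@H](O[Si](CC)(CC)CC)c1ccc(O[Si](C(C)C)(C(C)C)C(C)C)c(OC)c1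
F6 | step 6 | (3R,4R)-3-({3-methoxy-4-[tri(propan-2-yl)silyloxy]phenyl}methyl)-4-[(S)-{3-methoxy-4-[tri(propan-2-yl)silyloxy]phenyl}(triethylsilyloxy)methyl]oxolan-2-one | COc1cc(C[C@H]2C(=O)OC[C@@H]2[C@H](O[Si](CC)(CC)CC)c2ccc(O[Si](C(C)C)(C(C)C)C(C)C)c(OC)c2)ccc1O[Si](C(C)C)(C(C)C)C(C)C
F7 | step 5 | methyl (2S,3S)-2-ethenyl-3-hydroxy-3-{3-methoxy-4-[tri(propan-2-yl)silyloxy]phenyl}propanoate | COC(=O)[C@@H](C=C)[C@H](O)c1ccc(O[Si](C(C)C)(C(C)C)C(C)C)c(OC)c1
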